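## Retrosynthetic overview

1. The last bond is C12–C13. A Suzuki–Miyaura coupling joins the (E)-alkenylborane of an alkyne-bearing tetronic acid to the (E)-iodoalkene of the lactam half and gives the E,E-diene.
2. C4–C5: the 3-methyltetronic acid ring is bought intact. As its 2,4-bis(silyloxy)furan it is C5-allylated enantioselectively by a (Z)-allylic bromide under chiral ammonium fluoride ion-pair catalysis (new step, sets C4).
3. C7–C8: a Negishi coupling joins (Z)-3-iodo-2-methylallyl alcohol (Z fixed by anti-carbomagnesiation of propargyl alcohol) to the zinc reagent from (S)-α-methyl-γ-butyrolactone. C10 comes from iminium-catalysed transfer hydrogenation of an achiral enal, and the ester is later homologated to the alkyne.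
4. Lactam half: carboalumination/iodination of hept-6-yn-1-ol, oxidation, condensation with glyoxylic acid, then reductive amination with isopentylamine.
5. Ring order: a transient butyrolactone (made, then opened), then the 5-hydroxybutenolide, then the pyrrolinone. The tetronic ring is present from the start.

Locants used below: C1 (lactone C=O), C2 (C–Me), C3 (C–OH), C4 (ring CH–O), chain C5–C17 (Me on C6, C10, C14), lactam C18–C21.

Assumption: the SMILES is taken as drawn, (S) at C4, (S) at C10, 6Z,11E,13E. The step 9 catalyst enantiomer is chosen to give (S)-C4, which must be confirmed in the first run (both antipodes are catalogue items).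

## Route

Step 1
Reactants: 1 methyl pyruvate; 2 (triphenylphosphoranylidene)acetaldehyde
Product: 3 methyl (E)-2-methyl-4-oxobut-2-enoate
Conditions: 1 (1.5 equiv), CH2Cl2, rt, 24 h
Reagents that add atoms: none
Why: Wittig olefination of the activated α-keto ester carbonyl with a stabilised ylide (excess 1 suppresses a second olefination); the E isomer dominates, and any Z isomer is harmless because step 2 is stereoconvergent.

Step 2
Reactants: 3 methyl (E)-2-methyl-4-oxobut-2-enoate
Product: 6 (S)-3-methyldihydrofuran-2(3H)-one, via methyl (S)-2-methyl-4-oxobutanoate 4 (not isolated), via methyl (S)-4-hydroxy-2-methylbutanoate 5 (not isolated)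
Conditions: (R)-2-tert-butyl-3-methylimidazolidin-4-one·Cl3CCO2H (20 mol %), Hantzsch ester (1.2 equiv), CHCl3, −30 °C; then MeOH, NaBH4, 0 °C; then 1 M HCl, rt
Reagents that add atoms: none
Why: Organocatalytic iminium transfer hydrogenation (MacMillan type): the E-iminium ion with CO2Me trans takes hydride on the face away from the tert-butyl group, which sets C10 as (S) (about 91 % ee for this substrate class, sense by analogy with β-methylcinnamaldehyde giving the (S)-product), and chemoselective aldehyde reduction followed by acid lactonisation does not touch the centre.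

Step 3
Reactants: 6 (S)-3-methyldihydrofuran-2(3H)-one
Product: 8 methyl (S)-4-iodo-2-methylbutanoate, via trimethylsilyl (S)-4-iodo-2-methylbutanoate 7 (not isolated)
Conditions: TMSI (1.2 equiv), CH2Cl2, 0 °C to rt; then MeOH, rt
Reagents that add atoms: iodotrimethylsilane C[Si](C)(C)I; methanol CO
Why: Silyl iodide lactone opening (O-silylation, then SN2 of iodide at the O–CH2 carbon) followed by acid-catalysed methanolysis of the silyl ester; the stereocentre is not involved.

Step 4
Reactants: 9 prop-2-yn-1-ol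
Product: 11 (Z)-3-iodo-2-methylprop-2-en-1-ol, via (Z)-[3-(bromomagnesiooxy)-2-methylprop-1-en-1-yl]magnesium bromide 10 (not isolated)
Conditions: MeMgBr (2.5 equiv), CuI (15 mol %), THF, −10 °C to rt; then I2, THF, 0 °C
Reagents that add atoms: methylmagnesium bromide C[Mg]Br; iodine II
Why: Copper-catalysed, alkoxide-directed anti-carbomagnesiation of a propargylic alcohol puts Me on C2 and Mg on C3 cis to CH2O (five-membered chelate), and iodinolysis with retention gives the Z iodide only.

Step 5
Reactants: 8 methyl (S)-4-iodo-2-methylbutanoate; 11 (Z)-3-iodo-2-methylprop-2-en-1-ol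
Product: 13 methyl (2S,5Z)-7-hydroxy-2,6-dimethylhept-5-enoate, via [(S)-4-methoxy-3-methyl-4-oxobutyl]zinc iodide 12 (not isolated)
Conditions: 8 (1.6 equiv), Zn dust (BrCH2CH2Br, TMSCl activation), THF, 40 °C; then slow addition to 11, PdCl2(dppf) (3 mol %), THF, rt
Reagents that add atoms: none
Why: Negishi sp3–sp2 cross-coupling: direct zinc insertion tolerates the ester, alkylzinc iodides are protonated by the alcohol only slowly, and oxidative addition/reductive elimination proceed with retention, so the Z geometry of 11 is carried into C6=C7.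

Step 6
Reactants: 13 methyl (2S,5Z)-7-hydroxy-2,6-dimethylhept-5-enoate
Product: 15 (2Z,6S)-2,6-dimethyloct-2-en-7-yn-1-ol, via (2S,5Z)-7-hydroxy-2,6-dimethylhept-5-enal 14 (not isolated)
Conditions: DIBAL-H (2.3 equiv), CH2Cl2, −78 °C; MeOH; then K2CO3, Ohira–Bestmann reagent, MeOH, 0 °C to rt
Reagents that add atoms: dimethyl (1-diazo-2-oxopropyl)phosphonate CC(=O)C(=[N+]=[N-])P(=O)(OC)OC
Why: One-pot partial ester reduction (stable aluminium hemiacetal at −78 °C) and Seyferth–Gilbert homologation in the Ohira–Bestmann variant; the mild carbonate base leaves the α-methyl centre intact.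

Step 7
Reactants: 15 (2Z,6S)-2,6-dimethyloct-2-en-7-yn-1-ol
Product: 16 (3S,6Z)-8-bromo-3,7-dimethyloct-6-en-1-yne
Conditions: CBr4, PPh3, CH2Cl2, −30 to 0 °C; used at once
Reagents that add atoms: carbon tetrabromide BrC(Br)(Br)Br
Why: Appel bromination of a primary allylic alcohol is an SN2 process at low temperature, so there is no allylic transposition or Z/E leakage.

Step 8
Reactants: 17 3-methyltetronic acid (4-hydroxy-3-methylfuran-2(5H)-one)
Product: 18 2,4-bis[(tert-butyldimethylsilyl)oxy]-3-methylfuran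
Conditions: TBSOTf (2.3 equiv), Et3N (3 equiv), CH2Cl2, 0 °C; pentane extraction, short basic alumina plug
Reagents that add atoms: tert-butyldimethylsilyl triflate CC(C)(C)[Si](C)(C)OS(=O)(=O)C(F)(F)F
Why: Silylation of the acidic OH and then soft enolisation (silyl triflate/amine) of the resulting 4-silyloxybutenolide gives the aromatic 2-silyloxyfuran, a neutral equivalent of the tetronic acid dianion.

Step 9
Reactants: 16 (3S,6Z)-8-bromo-3,7-dimethyloct-6-en-1-yne; 18 2,4-bis[(tert-butyldimethylsilyl)oxy]-3-methylfuran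
Product: 20 (5S)-5-[(2Z,6S)-2,6-dimethyloct-2-en-7-yn-1-yl]-4-hydroxy-3-methylfuran-2(5H)-one, via (5S)-4-[(tert-butyldimethylsilyl)oxy]-5-[(2Z,6S)-2,6-dimethyloct-2-en-7-yn-1-yl]-3-methylfuran-2(5H)-one 19 (not isolated)
Conditions: 18 (1.5 equiv), 3,4,5-trifluorophenyl-NAS bromide (N-spiro bis-binaphthyl ammonium salt, 5 mol %, the enantiomer that gives (S)-C4), anhydrous CsF (1.6 equiv), toluene/CH2Cl2 4:1, −40 °C; then MeOH, 10 % aq. citric acid, rt
Reagents that add atoms: none
Why: Proposed new method: insoluble CsF enters the organic phase only as the chiral ammonium fluoride (so there is no racemic background), which strips the ketene-acetal silyl group of 18 and leaves a tight chiral ammonium furan-2-olate ion pair; this dienolate has its largest HOMO coefficient at C5 (dienolate terminus and β-carbon of the 4-silyl enol ether, C3 being blocked by methyl), so it displaces the primary allylic bromide by SN2 with the Z geometry retained, while the binaphthyl walls cover one face of the flat anion so that C4 is formed as (S) under pure catalyst control (C10 is too remote to interfere); because no Brønsted base is present and the product stays O-silylated until the acidic quench, the new C–H is not epimerised and is not alkylated again; the closest known reaction types are asymmetric phase-transfer allylation of enolates with N-spiro or cinchona ammonium salts, chiral ammonium fluoride- or phenoxide-triggered reactions of silyl nitronates and 2-silyloxyfurans, and the racemic C5-allylation of lithiated tetronates, whereas an enantioselective C5-alkylation of a tetronic acid with an alkyl halide has not been described.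

Step 10
Reactants: 21 hept-6-yn-1-ol
Product: 23 (E)-7-iodo-6-methylhept-6-en-1-ol, via dimethylaluminium (E)-7-(dimethylalumanyl)-6-methylhept-6-en-1-olate 22 (not isolated)
Conditions: Me3Al (3 equiv), Cp2ZrCl2 (25 mol %), CH2Cl2, 0 °C to rt; then I2, THF, −30 °C
Reagents that add atoms: trimethylaluminium C[Al](C)C; iodine II
Why: Negishi zirconium-catalysed syn-methylalumination of a terminal alkyne (Me on the internal carbon) and iodinolysis with retention give the E trisubstituted iodoalkene; the free OH is masked in situ as its aluminium alkoxide.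

Step 11
Reactants: 23 (E)-7-iodo-6-methylhept-6-en-1-ol
Product: 24 (E)-7-iodo-6-methylhept-6-enal
Conditions: TEMPO (10 mol %), PhI(OAc)2 (1.1 equiv), CH2Cl2, rt
Reagents that add atoms: none
Why: TEMPO/PhI(OAc)2 oxoammonium oxidation stops at the aldehyde and does not touch the iodoalkene.

Step 12
Reactants: 24 (E)-7-iodo-6-methylhept-6-enal; 25 glyoxylic acid
Product: 26 5-hydroxy-4-[(E)-5-iodo-4-methylpent-4-en-1-yl]furan-2(5H)-one (racemic, epimerisable lactol)
Conditions: 25 (50 % aq., 1.1 equiv), morpholine·HCl (1.1 equiv), dioxane/H2O, reflux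
Reagents that add atoms: none
Why: Amine-mediated aldol (Mannich-type) condensation of the morpholine enamine of 24 with glyoxylic acid, dehydration and lactol closure; the only α-carbon of 24 becomes C18, so the 4-substituted 5-hydroxybutenolide is the sole regioisomer.

Step 13
Reactants: 26 5-hydroxy-4-[(E)-5-iodo-4-methylpent-4-en-1-yl]furan-2(5H)-one; 27 3-methylbutan-1-amine
Product: 29 4-[(E)-5-iodo-4-methylpent-4-en-1-yl]-1-(3-methylbutyl)-1,5-dihydro-2H-pyrrol-2-one, via (2Z,7E)-8-iodo-7-methyl-3-{[(3-methylbutyl)amino]methyl}octa-2,7-dienoic acid 28 (not isolated)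
Conditions: 27 (1.1 equiv), NaBH(OAc)3 (1.5 equiv), AcOH, CH2Cl2, rt
Reagents that add atoms: none
Why: Reductive amination of the masked (Z)-4-oxoenoic acid, as is well established for 5-hydroxybutenolides and mucohalic acids; the cis γ-amino acid lactamises spontaneously and the conjugated C=C is not reduced.

Step 14
Reactants: 20 (5S)-5-[(2Z,6S)-2,6-dimethyloct-2-en-7-yn-1-yl]-4-hydroxy-3-methylfuran-2(5H)-one; 29 4-[(E)-5-iodo-4-methylpent-4-en-1-yl]-1-(3-methylbutyl)-1,5-dihydro-2H-pyrrol-2-one
Product: 31 target, via (5S)-4-[(dicyclohexylboranyl)oxy]-5-[(2Z,6S,7E)-8-(dicyclohexylboranyl)-2,6-dimethylocta-2,7-dien-1-yl]-3-methylfuran-2(5H)-one 30 (not isolated)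
Conditions: Cy2BH (2.2 equiv, made in the flask from BH3·SMe2 and cyclohexene), THF, 0 °C; then 29, PdCl2(dppf) (5 mol %), 3 M aq. K3PO4, THF, rt to 40 °C; 1 M HCl work-up
Reagents that add atoms: none
Why: Syn, anti-Markovnikov hydroboration of the terminal alkyne (much faster than the trisubstituted alkene; the acidic OH only consumes one equivalent of borane) followed by Suzuki–Miyaura alkenyl–alkenyl coupling with retention at both partners gives the 11E,13E-diene, and under base the tetronate anion is a spectator whose C4–H cannot be removed.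

## Compound list

1 | methyl pyruvate | CC(=O)C(=O)OC | starting material
2 | (triphenylphosphoranylidene)acetaldehyde | O=CC=P(c1ccccc1)(c1ccccc1)c1ccccc1 | starting material
3 | methyl (E)-2-methyl-4-oxobut-2-enoate | COC(=O)/C(C)=C/C=O | intermediate
4 | methyl (S)-2-methyl-4-oxobutanoate | O=CC[C@H](C)C(=O)OC | intermediate
5 | methyl (S)-4-hydroxy-2-methylbutanoate | OCC[C@H](C)C(=O)OC | intermediate
6 | (S)-3-methyldihydrofuran-2(3H)-one | C[C@H]1CCOC1=O | intermediate
7 | trimethylsilyl (S)-4-iodo-2-methylbutanoate | ICC[C@H](C)C(=O)O[Si](C)(C)C | intermediate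
8 | methyl (S)-4-iodo-2-methylbutanoate | ICC[C@H](C)C(=O)OC | intermediate
9 | prop-2-yn-1-ol | C#CCO | starting material
10 | (Z)-[3-(bromomagnesiooxy)-2-methylprop-1-en-1-yl]magnesium bromide | Br[Mg]OC/C(C)=C\[Mg]Br | intermediate
11 | (Z)-3-iodo-2-methylprop-2-en-1-ol | OC/C(C)=C\I | intermediate
12 | [(S)-4-methoxy-3-methyl-4-oxobutyl]zinc iodide | I[Zn]CC[C@H](C)C(=O)OC | intermediate
13 | methyl (2S,5Z)-7-hydroxy-2,6-dimethylhept-5-enoate | OC/C(C)=C\CC[C@H](C)C(=O)OC | intermediate
14 | (2S,5Z)-7-hydroxy-2,6-dimethylhept-5-enal | OC/C(C)=C\CC[C@H](C)C=O | intermediate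
15 | (2Z,6S)-2,6-dimethyloct-2-en-7-yn-1-ol | OC/C(C)=C\CC[C@H](C)C#C | intermediate
16 | (3S,6Z)-8-bromo-3,7-dimethyloct-6-en-1-yne | BrC/C(C)=C\CC[C@H](C)C#C | intermediate
17 | 3-methyltetronic acid | CC1=C(O)COC1=O | starting material
18 | 2,4-bis[(tert-butyldimethylsilyl)oxy]-3-methylfuran | CC1=C(O[Si](C)(C)C(C)(C)C)OC=C1O[Si](C)(C)C(C)(C)C | intermediate
19 | (5S)-4-[(tert-butyldimethylsilyl)oxy]-5-[(2Z,6S)-2,6-dimethyloct-2-en-7-yn-1-yl]-3-methylfuran-2(5H)-one | CC1=C(O[Si](C)(C)C(C)(C)C)[C@H](C/C(C)=C\CC[C@H](C)C#C)OC1=O | intermediate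
20 | (5S)-5-[(2Z,6S)-2,6-dimethyloct-2-en-7-yn-1-yl]-4-hydroxy-3-methylfuran-2(5H)-one | CC1=C(O)[C@H](C/C(C)=C\CC[C@H](C)C#C)OC1=O | intermediate
21 | hept-6-yn-1-ol | C#CCCCCCO | starting material
22 | dimethylaluminium (E)-7-(dimethylalumanyl)-6-methylhept-6-en-1-olate | C[Al](C)OCCCCC/C(C)=C/[Al](C)C | intermediate
23 | (E)-7-iodo-6-methylhept-6-en-1-ol | OCCCCC/C(C)=C/I | intermediate
24 | (E)-7-iodo-6-methylhept-6-enal | O=CCCCC/C(C)=C/I | intermediate
25 | glyoxylic acid | O=CC(=O)O | starting material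
26 | 5-hydroxy-4-[(E)-5-iodo-4-methylpent-4-en-1-yl]furan-2(5H)-one (racemic lactol) | O=C1C=C(CCC/C(C)=C/I)C(O)O1 | intermediate
27 | 3-methylbutan-1-amine | CC(C)CCN | starting material
28 | (2Z,7E)-8-iodo-7-methyl-3-{[(3-methylbutyl)amino]methyl}octa-2,7-dienoic acid | OC(=O)/C=C(\CNCCC(C)C)CCC/C(C)=C/I | intermediate
29 | 4-[(E)-5-iodo-4-methylpent-4-en-1-yl]-1-(3-methylbutyl)-1,5-dihydro-2H-pyrrol-2-one | O=C1C=C(CCC/C(C)=C/I)CN1CCC(C)C | intermediate
30 | (5S)-4-[(dicyclohexylboranyl)oxy]-5-[(2Z,6S,7E)-8-(dicyclohexylboranyl)-2,6-dimethylocta-2,7-dien-1-yl]-3-methylfuran-2(5H)-one | CC1=C(OB(C2CCCCC2)C2CCCCC2)[C@H](C/C(C)=C\CC[C@H](C)/C=C/B(C2CCCCC2)C2CCCCC2)OC1=O | intermediate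
31 | (5S)-4-hydroxy-3-methyl-5-{(2Z,6S,7E,9E)-2,6,10-trimethyl-13-[1-(3-methylbutyl)-5-oxo-2,5-dihydro-1H-pyrrol-3-yl]trideca-2,7,9-trien-1-yl}furan-2(5H)-one | CC1=C(O)[C@H](C/C(C)=C\CC[C@H](C)/C=C/C=C(\C)CCCC2=CC(=O)N(CCC(C)C)C2)OC1=O | target

## Step count and risks

Total step count: 14.
Longest linear sequence: 8 (steps 1, 2, 3, 5, 6, 7, 9, 14).

**Step 9 (new reaction).** Enantioselectivity, the C5/C3/O ratio and fluoride turnover are untested.
- The fallback sets out from 16 and returns at 20. It uses known auxiliary and Dieckmann chemistry.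
- The sodium enolate (NaHMDS, THF, −78 °C) of (R)-4-benzyl-3-{[(4-methoxybenzyl)oxy]acetyl}oxazolidin-2-one is alkylated with 16 to give (R)-4-benzyl-3-{(2S,4Z,8S)-2-[(4-methoxybenzyl)oxy]-4,8-dimethyldec-4-en-9-ynoyl}oxazolidin-2-one F1.
- NaOMe in MeOH gives methyl (2S,4Z,8S)-2-[(4-methoxybenzyl)oxy]-4,8-dimethyldec-4-en-9-ynoate F2.
- DDQ in wet CH2Cl2 gives methyl (2S,4Z,8S)-2-hydroxy-4,8-dimethyldec-4-en-9-ynoate F3.
- Propionic anhydride/DMAP gives methyl (2S,4Z,8S)-4,8-dimethyl-2-(propanoyloxy)dec-4-en-9-ynoate F4.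
- Dieckmann cyclisation with LiHMDS (3.2 equiv, THF, −78 to 0 °C) and acidification gives 20.

**Step 14.** The free tetronic acid may bind boron or palladium, and the alkenylborane may protodeboronate.
- The fallback sets out from 20 (with 29) and returns at 31. It switches to a protected Stille union.
- Me2SO4/K2CO3 in acetone gives (5S)-5-[(2Z,6S)-2,6-dimethyloct-2-en-7-yn-1-yl]-4-methoxy-3-methylfuran-2(5H)-one F5.
- Pd-catalysed hydrostannation (Bu3SnH, PdCl2(PPh3)2) gives (5S)-5-[(2Z,6S,7E)-2,6-dimethyl-8-(tributylstannyl)octa-2,7-dien-1-yl]-4-methoxy-3-methylfuran-2(5H)-one F6.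
- Stille coupling with 29 (Pd2(dba)3, AsPh3, CuI, DMF, rt) gives the O-methyl derivative of the target, F7.
- Nucleophilic demethylation with n-PrSLi in DMF gives 31.

**Step 5.** The unprotected alcohol may protonate the zinc reagent, and some Z to E erosion on palladium is possible.
- The fallback sets out from 8 (with 11) and returns at 13. It replaces the organozinc by an air- and water-stable organoboron partner.
- Copper-catalysed borylation of 8 (B2pin2, CuI, PPh3, LiOMe, DMF) gives methyl (S)-2-methyl-4-(4,4,5,5-tetramethyl-1,3,2-dioxaborolan-2-yl)butanoate F8.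
- Aqueous KHF2 in MeOH gives potassium [(S)-4-methoxy-3-methyl-4-oxobutyl]trifluoroborate F9.
- F9 couples with unprotected 11 under alkyltrifluoroborate Suzuki–Miyaura conditions (PdCl2(dppf), Cs2CO3, toluene/H2O, 80 °C) to give 13.

## Further compounds

F1 | step 9 | (R)-4-benzyl-3-{(2S,4Z,8S)-2-[(4-methoxybenzyl)oxy]-4,8-dimethyldec-4-en-9-ynoyl}oxazolidin-2-one | O=C1OC[C@@H](Cc2ccccc2)N1C(=O)[C@H](C/C(C)=C\CC[C@H](C)C#C)OCc1ccc(OC)cc1
F2 | step 9 | methyl (2S,4Z,8S)-2-[(4-methoxybenzyl)oxy]-4,8-dimethyldec-4-en-9-ynoate | COC(=O)[C@H](C/C(C)=C\CC[C@H](C)C#C)OCc1ccc(OC)cc1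
F3 | step 9 | methyl (2S,4Z,8S)-2-hydroxy-4,8-dimethyldec-4-en-9-ynoate | COC(=O)[C@H](C/C(C)=C\CC[C@H](C)C#C)O
F4 | step 9 | methyl (2S,4Z,8S)-4,8-dimethyl-2-(propanoyloxy)dec-4-en-9-ynoate | COC(=O)[C@H](C/C(C)=C\CC[C@H](C)C#C)OC(=O)CC
F5 | step 14 | (5S)-5-[(2Z,6S)-2,6-dimethyloct-2-en-7-yn-1-yl]-4-methoxy-3-methylfuran-2(5H)-one | CC1=C(OC)[C@H](C/C(C)=C\CC[C@H](C)C#C)OC1=O
F6 | step 14 | (5S)-5-[(2Z,6S,7E)-2,6-dimethyl-8-(tributylstannyl)octa-2,7-dien-1-yl]-4-methoxy-3-methylfuran-2(5H)-one | CC1=C(OC)[C@H](C/C(C)=C\CC[C@H](C)/C=C/[Sn](CCCC)(CCCC)CCCC)OC1=O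
F7 | step 14 | O-methyl derivative of the target | CC1=C(OC)[C@H](C/C(C)=C\CC[C@H](C)/C=C/C=C(\C)CCCC2=CC(=O)N(CCC(C)C)C2)OC1=O
F8 | step 5 | methyl (S)-2-methyl-4-(4,4,5,5-tetramethyl-1,3,2-dioxaborolan-2-yl)butanoate | CC1(C)OB(CC[C@H](C)C(=O)OC)OC1(C)C
F9 | step 5 | potassium [(S)-4-methoxy-3-methyl-4-oxobutyl]trifluoroborate | [K+].F[B-](F)(F)CC[C@H](C)C(=O)OC
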